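**Plan**
- Retrosynthesis (locants of 11H-dibenzo[b,e][1,4]dioxepin-11-one: ring A = C1–C4a/C11a, ether O5, ring B = C5a–C9a, lactone O10–C11): first cut the pyranone ring at C7–C(=O) and O8–C(CH3)2, then the lactone bond C11–O10, then the diaryl ether bond C4a–O5.
- This gives 3-methylbut-2-enoic acid, a ring A fluoroarene from 2,6-difluoro-4-methylbenzaldehyde and a ring B phenol from 2,4-dihydroxy-6-methylbenzaldehyde.
- Forward: ring A (SNAr, para-bromination, carbonylation) and ring B (benzylation, Dakin oxidation) are joined by SNAr at the fluoride flanked by formyl and ester; global debenzylation and lactonisation close the seven-membered ring.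
- Last ring: a one-pot acylation/Fries shift/oxa-Michael annulation of the tricyclic diol with the C5 acid builds the 2,2-dimethylpyranone (two bonds, five carbons) in the final step.
- Enabling feature: C7–H of ring B is ortho to the free O8–H, para to the lactone oxygen O10 and ortho to the C6 methyl, while ring A is switched off by its formyl and lactone carbonyl groups.
- Stereochemistry: the target has no stereocentre (its only sp3 ring carbon bears two methyl groups), so nothing has to be set.

Key step: step 9

Remark: the three starting materials are taken as purchasable; the fluoro aldehyde would otherwise be one lithiation/formylation step from 3,5-difluorotoluene.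

**Step 1**
Reactants: 1 2,6-difluoro-4-methylbenzaldehyde
Product: 2 2-(benzyloxy)-6-fluoro-4-methylbenzaldehyde
Conditions: BnOH (1.0 equiv), NaH (1.05 equiv), THF, 0 °C → rt
Reagents that add atoms: benzyl alcohol OCc1ccccc1
Why: SNAr of sodium benzyloxide at one of the two equivalent fluorines ortho to the formyl group, where the symmetry of 1 removes any regiochemical question and the first alkoxy group slows a second substitution.

**Step 2**
Reactants: 2 2-(benzyloxy)-6-fluoro-4-methylbenzaldehyde
Product: 3 6-(benzyloxy)-3-bromo-2-fluoro-4-methylbenzaldehyde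
Conditions: NBS (1.05 equiv), cat. TFA, MeCN, rt, dark
Reagents that add atoms: N-bromosuccinimide O=C1CCC(=O)N1Br
Why: Electrophilic aromatic bromination should go para to the benzyloxy group (also ortho to F and CH3, meta to CHO), as in the para-bromination of 3-fluoroanisoles and 2-alkoxybenzaldehydes.

**Step 3**
Reactants: 3 6-(benzyloxy)-3-bromo-2-fluoro-4-methylbenzaldehyde
Product: 4 benzyl 4-(benzyloxy)-2-fluoro-3-formyl-6-methylbenzoate
Conditions: CO (1 atm), BnOH (3 equiv), Pd(OAc)2 (cat.), Xantphos (cat.), Et3N, toluene, 80 °C
Reagents that add atoms: carbon monoxide [C-]#[O+]; benzyl alcohol OCc1ccccc1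
Why: Pd-catalysed alkoxycarbonylation (Heck carbonylation) of the aryl bromide by oxidative addition, CO insertion and alcoholysis, with a weak amine base so that the activated fluoride is not displaced.

**Step 4**
Reactants: 5 2,4-dihydroxy-6-methylbenzaldehyde
Product: 6 2,4-bis(benzyloxy)-6-methylbenzaldehyde
Conditions: BnBr (2.4 equiv), K2CO3, DMF, 60 °C
Reagents that add atoms: benzyl bromide BrCc1ccccc1
Why: Williamson etherification of both phenols, the chelated ortho hydroxyl included under these forcing conditions.

**Step 5**
Reactants: 6 2,4-bis(benzyloxy)-6-methylbenzaldehyde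
Product: 8 2,4-bis(benzyloxy)-6-methylphenol, via aryl formate 7 (not isolated)
Conditions: mCPBA, CH2Cl2, 0 °C → rt; then KOH, MeOH–H2O, rt
Reagents that add atoms: mCPBA OOC(=O)c1cccc(Cl)c1
Why: Baeyer–Villiger (Dakin-type) oxidation in which the electron-rich aryl group migrates to oxygen, followed by hydrolysis of the formate to the phenol.

**Step 6**
Reactants: 4 benzyl 4-(benzyloxy)-2-fluoro-3-formyl-6-methylbenzoate; 8 2,4-bis(benzyloxy)-6-methylphenol
Product: 9 benzyl 4-(benzyloxy)-2-[2,4-bis(benzyloxy)-6-methylphenoxy]-3-formyl-6-methylbenzoate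
Conditions: Cs2CO3, DMF, N2, rt → 70 °C
Reagents that add atoms: none
Why: SNAr of the phenoxide of 8 at a fluoride activated by an ortho formyl and an ortho ester group should give the tetra-ortho-substituted diaryl ether with the ether oxygen fixed at the methyl-flanked position of ring B.

**Step 7**
Reactants: 9 benzyl 4-(benzyloxy)-2-[2,4-bis(benzyloxy)-6-methylphenoxy]-3-formyl-6-methylbenzoate
Product: 10 2-(2,4-dihydroxy-6-methylphenoxy)-3-formyl-4-hydroxy-6-methylbenzoic acid
Conditions: H2 (1 atm), 10% Pd/C, EtOAc, rt, stopped at complete debenzylation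
Reagents that add atoms: none
Why: Catalytic hydrogenolysis should cleave the three benzyl ethers and the benzyl ester faster than it reduces the formyl group, which is flanked by two ortho oxygen substituents.

**Step 8**
Reactants: 10 2-(2,4-dihydroxy-6-methylphenoxy)-3-formyl-4-hydroxy-6-methylbenzoic acid
Product: 11 3,8-dihydroxy-1,6-dimethyl-11-oxo-11H-dibenzo[b,e][1,4]dioxepine-4-carbaldehyde
Conditions: DCC (1.2 equiv), THF (0.01 M), 0 °C → rt
Reagents that add atoms: none
Why: Carbodiimide-mediated (Steglich-type) lactonisation in which only the ring B hydroxyl ortho to the ether oxygen can reach the activated acid (seven-membered ring), while the other two phenols cannot cyclise and dilution suppresses intermolecular esters.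

**Step 9**
Reactants: 11 3,8-dihydroxy-1,6-dimethyl-11-oxo-11H-dibenzo[b,e][1,4]dioxepine-4-carbaldehyde; 12 3-methylbut-2-enoic acid
Product: 15 Mollicellin A, via aryl ester 13 (not isolated), via enone 14 (not isolated)
Conditions: 12 (1.5 equiv), P2O5–MsOH (1:10 w/w), 60 °C
Reagents that add atoms: none
Why: In P2O5–MsOH acid 12 forms a mixed anhydride/acylium ion that O-acylates the free O8–H to aryl ester 13, an acid-mediated Fries shift (or direct Friedel–Crafts C-acylation) moves the 3-methylbut-2-enoyl group to C7 to give enone 14, and the protonated enone is trapped by O8 at its β-carbon. The closest known reaction type is the one-pot Friedel–Crafts acylation/oxa-Michael annulation of phenols with 3-methylbut-2-enoic acid in P2O5–MsOH or polyphosphoric acid to 2,2-dimethylchroman-4-ones. The pyranone ring closes by a 6-endo-trig oxa-Michael addition after the intermolecular C7–acyl bond is made, and no stereocentre arises because the new sp3 ring carbon bears two methyl groups. The step needs attack at C7 and not at C9 or on ring A: C7 is ortho to the free hydroxyl, para to the lactone oxygen O10 and ortho to the C6 methyl, C9 sits between two oxygens next to the inductively withdrawing acyloxy group, and ring A is deactivated by its formyl and lactone carbonyl groups with its hydroxyl held in a hydrogen bond to the formyl oxygen. It also needs the acylative and not the alkylative course (which would give a 4,4-dimethylchroman-2-one), which the dehydrating P2O5 medium secures by favouring the acylium ion over the tertiary carbocation. The formyl group is expected to survive because it is chelated and flanked by two ortho oxygen substituents, and ring closure removes the only strongly nucleophilic site of the molecule.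

**Compound list**
1 | 2,6-difluoro-4-methylbenzaldehyde | Cc1cc(F)c(C=O)c(F)c1 | starting material
2 | 2-(benzyloxy)-6-fluoro-4-methylbenzaldehyde | Cc1cc(F)c(C=O)c(OCc2ccccc2)c1 | intermediate
3 | 6-(benzyloxy)-3-bromo-2-fluoro-4-methylbenzaldehyde | Cc1cc(OCc2ccccc2)c(C=O)c(F)c1Br | intermediate
4 | benzyl 4-(benzyloxy)-2-fluoro-3-formyl-6-methylbenzoate | Cc1cc(OCc2ccccc2)c(C=O)c(F)c1C(=O)OCc1ccccc1 | intermediate
5 | 2,4-dihydroxy-6-methylbenzaldehyde | Cc1cc(O)cc(O)c1C=O | starting material
6 | 2,4-bis(benzyloxy)-6-methylbenzaldehyde | Cc1cc(OCc2ccccc2)cc(OCc2ccccc2)c1C=O | intermediate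
7 | 2,4-bis(benzyloxy)-6-methylphenyl formate | Cc1cc(OCc2ccccc2)cc(OCc2ccccc2)c1OC=O | intermediate
8 | 2,4-bis(benzyloxy)-6-methylphenol | Cc1cc(OCc2ccccc2)cc(OCc2ccccc2)c1O | intermediate
9 | benzyl 4-(benzyloxy)-2-[2,4-bis(benzyloxy)-6-methylphenoxy]-3-formyl-6-methylbenzoate | Cc1cc(OCc2ccccc2)c(C=O)c(Oc2c(C)cc(OCc3ccccc3)cc2OCc2ccccc2)c1C(=O)OCc1ccccc1 | intermediate
10 | 2-(2,4-dihydroxy-6-methylphenoxy)-3-formyl-4-hydroxy-6-methylbenzoic acid | Cc1cc(O)c(C=O)c(Oc2c(C)cc(O)cc2O)c1C(=O)O | intermediate
11 | 3,8-dihydroxy-1,6-dimethyl-11-oxo-11H-dibenzo[b,e][1,4]dioxepine-4-carbaldehyde | Cc1cc(O)c(C=O)c2c1C(=O)Oc1cc(O)cc(C)c1O2 | intermediate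
12 | 3-methylbut-2-enoic acid | CC(C)=CC(=O)O | starting material
13 | 4-formyl-3-hydroxy-1,6-dimethyl-11-oxo-11H-dibenzo[b,e][1,4]dioxepin-8-yl 3-methylbut-2-enoate | Cc1cc(O)c(C=O)c2c1C(=O)Oc1cc(OC(=O)C=C(C)C)cc(C)c1O2 | intermediate
14 | 3,8-dihydroxy-1,6-dimethyl-7-(3-methylbut-2-enoyl)-11-oxo-11H-dibenzo[b,e][1,4]dioxepine-4-carbaldehyde | Cc1cc(O)c(C=O)c2c1C(=O)Oc1cc(O)c(C(=O)C=C(C)C)c(C)c1O2 | intermediate
15 | Mollicellin A (the 2,2-dimethyl-2,3-dihydro-4H-pyran-4-one fused across C7–C8 of 11, ketone carbon on C7, ring oxygen on C8) | Cc1cc(O)c(C=O)c2c1C(=O)Oc1cc3c(c(C)c1O2)C(=O)CC(C)(C)O3 | target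

**Step count**
Total: 9 steps. Longest linear sequence: 7 steps (steps 1, 2, 3, 6, 7, 8, 9).

**Steps most likely to fail**

Step 9. The strongly acidic medium may divert the substrate into the alkylative course (tertiary cation attacking C7, then lactonisation), or promote condensation of the formyl group with ring B of a second molecule. The fallback sets out from 11 and comes back at enone 14, and so at 15. It makes the C7–C bond by cross-coupling and the ketone by a 1,3-oxygen shift, without a superacid. Iodination of 11 with NIS and cat. TsOH in MeCN at the same most nucleophilic carbon should give 3,8-dihydroxy-7-iodo-1,6-dimethyl-11-oxo-11H-dibenzo[b,e][1,4]dioxepine-4-carbaldehyde F1. Sonogashira coupling with 2-methylbut-3-yn-2-ol (Pd(PPh3)2Cl2, CuI, Et3N, THF, rt, to avoid 5-endo cyclisation to a benzofuran) should give 3,8-dihydroxy-7-(3-hydroxy-3-methylbut-1-yn-1-yl)-1,6-dimethyl-11-oxo-11H-dibenzo[b,e][1,4]dioxepine-4-carbaldehyde F2. A TsOH-catalysed Meyer–Schuster rearrangement in wet 1,2-dichloroethane at 60 °C should then give 14, which closes to 15 under the same catalysis.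

Step 6. Attack of the di-ortho-substituted phenoxide at a fluoride flanked by two carbonyl substituents may be so slow that O-alkyl cleavage of the benzyl ester by the phenoxide, or degradation of the aldehyde, overtakes substitution. The fallback sets out from 3 and 8 and comes back at 9, making the ether before the ester exists. SNAr of 8 on bromide 3 (Cs2CO3, DMF, 70 °C; the fluoride is flanked by formyl and the smaller bromine, and no benzyl ester is present) should give 6-(benzyloxy)-2-[2,4-bis(benzyloxy)-6-methylphenoxy]-3-bromo-4-methylbenzaldehyde F3. Pd-catalysed benzyloxycarbonylation of F3 (CO, BnOH, Pd(OAc)2, Xantphos, Et3N, toluene, 100 °C) should then give 9.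

Step 7. Over-reduction of the formyl group to hydroxymethyl or methyl may accompany cleavage of the four benzyl groups. The fallback sets out from 9 and comes back at 10, replacing reductive cleavage by Lewis-acid heterolysis. BCl3 with pentamethylbenzene as cation scavenger (CH2Cl2, −78 °C → 0 °C) should cleave the benzyl ethers and the benzyl ester without any reducing agent; this fallback makes no new compound (F0).

**Further compounds**
F1 | step 9 | 3,8-dihydroxy-7-iodo-1,6-dimethyl-11-oxo-11H-dibenzo[b,e][1,4]dioxepine-4-carbaldehyde | Cc1cc(O)c(C=O)c2c1C(=O)Oc1cc(O)c(I)c(C)c1O2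
F2 | step 9 | 3,8-dihydroxy-7-(3-hydroxy-3-methylbut-1-yn-1-yl)-1,6-dimethyl-11-oxo-11H-dibenzo[b,e][1,4]dioxepine-4-carbaldehyde | Cc1cc(O)c(C=O)c2c1C(=O)Oc1cc(O)c(C#CC(C)(C)O)c(C)c1O2
F3 | step 6 | 6-(benzyloxy)-2-[2,4-bis(benzyloxy)-6-methylphenoxy]-3-bromo-4-methylbenzaldehyde | Cc1cc(OCc2ccccc2)c(C=O)c(Oc2c(C)cc(OCc3ccccc3)cc2OCc2ccccc2)c1Br
F0 | step 7 | none | none
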